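## Analysis of the target

Target 18 is a benzofuran substituted at every position except C5. Ring A (C3a–C7a) carries hydroxyls at C4 and C6 and a 2-(4-hydroxyphenyl)prop-2-enoyl group at C7 (its aryl group is ring E). The furan carries a 4-hydroxyphenyl group (ring C) at C2 and a 2,4-dihydroxybenzoyl group (ring D) at C3. There is no stereocentre and no configurational double bond, so the problem is one of regiochemistry and functional-group tolerance. The sensitive unit is the α-methylene ketone at C7: it lies ortho to the free C6 hydroxyl and can close by 6-endo oxa-Michael addition to a 3-arylchroman-4-one, or take up external nucleophiles, and base catalyses both. Six free phenols make the compound air-sensitive in base, and the C3 carbonyl is a crowded diaryl ketone wedged between ring C and the C4 oxygen. Stepwise aromatic substitution on ring A would have to tell C5 from C7, which is the main difficulty of a conventional approach. The feature the plan rests on is that C7, its carbonyl, the α-carbon with ring E, the methylene carbon and the C6 oxygen together are the retro-oxa-Michael form of an isoflavanone. The parent isoflavone with this ring A is genistein 6, whose hydrogen-bonded 5-OH lies where furan O1 must be attached (C7a) and whose C6–H lies at the future C3a.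

## Retrosynthetic reasoning

The last disconnection is a reconnection: joining the C6 oxygen of 18 to the methylene carbon gives the dihydropyranone of isoflavanone 16. The ortho-hydroxyaryl α-methylene ketone is the least tolerant function of 18 and should exist for one operation only; as a closed ring it is inert to acid, hydride and palladium. Forward, excess base must take 16 through C8 deprotonation and β-elimination of the aryloxide to hexaphenoxide 17, and cold protonation must return neutral 18 before the oxygen can add back.

The five phenols of 16 are traced to methoxymethyl ethers in 15, so that acid is used while the enone is still masked. The C7–C8 single bond of 15 is traced through enolate 14 to the C7=C8 double bond of isoflavone 13. No skeletal bond is cut; the gain is a flat, fully aromatic chromone that is robust in the coupling chemistry before it. Forward, a hindered hydride must add to C7 and leave the C3 aroyl ketone alone.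

Three bonds around the furan are then cut at once: O1–C2, C3–C(=O) and C(=O)–ring D. This divides 13 into alkynylphenol 11, aryl iodide 5 and carbon monoxide 12. Compound 11 already holds ring A with both its oxygens, the future C7 carbonyl, ring E and the future methylene carbon. Cutting here and not at the C7 acyl bond means that no acylation has to choose between C5 and C7 and no methylenation beside a free phenol is needed. Cutting all three bonds rather than only the C3–acyl bond avoids acylating an electron-rich benzofuran at a hindered position. Forward, an aroyl–palladium species must activate the alkyne, the phenol must close 5-endo-dig, and the acyl group must be delivered to C3.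

The aryl–alkyne bond at C6 of the isoflavone is cut next, giving 6-iodide 9 and arylacetylene 3. The 5-oxygen is carried as an acetate in 9 and 10 so that the coupling cannot run on to a furan lacking the acyl group. The only free phenol of 11 is then revealed in a separate mild step directly before it is needed.

Removal of the acetyl group and of iodine leads through 8 to 7, and removal of two acetals to 6. The C–I bond is placed at C6 because this is the position ortho to the one hydroxyl that stays free when 6 is etherified. The same hydrogen-bonded 5-OH that resists alkylation therefore directs the halogen and later becomes O1.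

Alkyne 3 is traced by one-carbon homologation to aldehyde 2 and by acetal protection to 1; iodide 5 comes from 4 in one step. Both side pieces carry the same acetal as 7, so that one acidic step frees all five phenols.

## Alternatives that were turned down

Alternative 1: Ring A is taken apart at C7a–C7, C6–C7, C4–C5 and C3a–C4, leaving a tetrasubstituted furan. In the forward key step, irradiation of diazo ketone A2 triggers a Wolff rearrangement; [2+2] addition of ethoxyacetylene A3, thermal four-electron ring opening and six-electron closure onto furan C3 give phenol A1.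
- For: ring A is assembled with its two oxygens in fixed positions and already differentiated (free C4-OH, C6 ether), and no aromatic substitution selectivity is involved up to that point.
- Against: A1 has hydrogen at C7, so the whole 2-arylacryloyl unit must still be added by acylation of a ring on which C5, between two oxygens, competes with C7. The following α-methylenation beside a phenol closes to a chromanone in any case. A2 is a multi-step target in itself and carries a diaryl ketone chromophore that can divert the photochemistry. Three methyl ethers and one ethyl ether must finally be cleaved with strong Lewis acid.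
- Comparison: this alternative is stronger in that ring A regiochemistry needs no directing effect and no halogenation. It is several steps longer and postpones the hardest substituent, whereas the chosen route obtains ring A, the C7 carbonyl, ring E and the methylene carbon in one purchased compound, 6.

Alternative 2: The C6–O and C7–C(=O) bonds are cut, leading to a benzofuran with a C6–C7 triple bond and arylacetic acid A6. In the forward key step, fluoride-induced loss of the silyl and sulfonate groups from silyl triflate A5 unmasks that triple bond. The carboxylate of A6 adds through oxygen at C6, the C7 carbanion (stabilized by the neighbouring ring oxygen) attacks the carboxyl carbon, and collapse of the four-membered adduct gives ortho-hydroxy ketone A4.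
- For: phenol and acyl group are set in one step with predictable orientation, and the protecting groups are the same as in the chosen route.
- Against: A5 presupposes the complete 2-aryl-3-aroylbenzofuran with vicinal silyl and sulfonate groups on a fully substituted ring, so the core problem is only moved upstream. Proton transfer from the acidic methylene of A6 can stop the sequence after O-arylation without acyl transfer. A4 still needs methylenation next to a free phenol, which closes to a chromanone of the type of 15 and so leads to the same final opening.
- Comparison: it is equal in protecting-group logic and stronger in freedom to vary the C7 acyl group. It adds steps before and after its key step without removing the end-game risk, whereas the chosen route takes the C6-oxygen/C7-acyl relationship directly from 6.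

Alternative 3: The furan bonds C3–C3a and O1–C2 are cut, leading to N-aryloxy enaminone A8, which comes from diketone A9 and O-arylhydroxylamine A10. In the forward key step, acid induces the [3,3] shift of A8 with N–O cleavage and C3–C3a formation; the liberated phenol adds to the iminium carbon to make O1–C2, and the nitrogen is expelled to give A7.
- For: it is the shortest entry to the 2-aryl-3-aroylbenzofuran, needs no metal and no CO, and the symmetric aryloxy group makes the shift itself regiochemically unambiguous.
- Against: condensation of A10 with the unsymmetrical A9 can occur at either carbonyl, so rings C and D may end up exchanged. A7 again has hydrogen at C7 and faces the C5/C7 acylation problem and the methylenation. Five methyl ethers leave only harsh Lewis-acid cleavage, which the enone does not tolerate.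
- Comparison: this alternative is clearly stronger in step count to the bicyclic core. The chosen route is stronger for everything on ring A and ends with protecting groups that come off under mild acid.

Key step: step 9

Remark: the C8 centre of 15 and 16 is carried as a racemate because step 12 turns it into an sp2 carbon. Locants of 7–11 follow chromen-4-one numbering, those of 13–16 furo[2,3-f]chromen-9-one numbering (O1, C2, C3, C3a, C4, C5, C5a, O6, C7, C8, C9, C9a, C9b), and those of 18 benzofuran numbering.

## Route

Step 1
Reactants: 1 4-hydroxybenzaldehyde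
Product: 2 4-(methoxymethoxy)benzaldehyde
Conditions: MOMCl, i-Pr2NEt, CH2Cl2, 0 °C → rt
Reagents that add atoms: chloromethyl methyl ether (MOMCl), COCCl
Why: Williamson-type O-alkylation of the phenol by the reactive chloromethyl ether (MOM protection); the aldehyde is not affected.

Step 2
Reactants: 2 4-(methoxymethoxy)benzaldehyde
Product: 3 1-ethynyl-4-(methoxymethoxy)benzene
Conditions: Ohira–Bestmann reagent, K2CO3, MeOH, 0 °C → rt
Reagents that add atoms: dimethyl (1-diazo-2-oxopropyl)phosphonate (Ohira–Bestmann reagent), COP(=O)(OC)C(=[N+]=[N-])C(C)=O
Why: Seyferth–Gilbert homologation in the Ohira–Bestmann variant: methanolysis of the acetyl group frees the diazomethylphosphonate anion, olefination of the aldehyde gives a diazoalkene, and loss of N2 with 1,2-hydrogen shift gives the terminal alkyne. Electron-rich benzaldehydes are good substrates and the MOM ether is inert to K2CO3.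

Step 3
Reactants: 4 4-iodobenzene-1,3-diol (4-iodoresorcinol)
Product: 5 1-iodo-2,4-bis(methoxymethoxy)benzene
Conditions: MOMCl (2.5 equiv), i-Pr2NEt, CH2Cl2, 0 °C → rt
Reagents that add atoms: chloromethyl methyl ether (MOMCl), COCCl
Why: Double MOM etherification of both phenols; the ortho iodine does not hinder O-alkylation and the C–I bond is untouched.

Step 4
Reactants: 6 genistein
Product: 7 5-hydroxy-7-(methoxymethoxy)-3-[4-(methoxymethoxy)phenyl]-4H-chromen-4-one
Conditions: MOMCl (2.3 equiv), K2CO3, acetone, 0 °C → rt
Reagents that add atoms: chloromethyl methyl ether (MOMCl), COCCl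
Why: Selective phenol etherification: the 7- and 4'-hydroxyls are the acidic, unhindered phenols, whereas the 5-OH is held in a hydrogen bond to the C4 carbonyl and is not alkylated by a weak heterogeneous base.

Step 5
Reactants: 7 5-hydroxy-7-(methoxymethoxy)-3-[4-(methoxymethoxy)phenyl]-4H-chromen-4-one
Product: 8 5-hydroxy-6-iodo-7-(methoxymethoxy)-3-[4-(methoxymethoxy)phenyl]-4H-chromen-4-one
Conditions: BnMe3N·ICl2 (1.05 equiv), CaCO3, CH2Cl2–MeOH (5:2), rt
Reagents that add atoms: benzyltrimethylammonium dichloroiodate, C[N+](C)(C)Cc1ccccc1.Cl[I-]Cl
Why: Electrophilic aromatic iodination; the free chelated 5-OH directs to its ortho position C6, which is also ortho to the 7-alkoxy group, a pattern established for 5-hydroxy-7-alkoxychromones with this reagent, and CaCO3 takes up HCl so that the acetals survive. The position of iodine should be confirmed by a long-range C–H correlation from the chelated hydroxyl proton before going on.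

Step 6
Reactants: 8 5-hydroxy-6-iodo-7-(methoxymethoxy)-3-[4-(methoxymethoxy)phenyl]-4H-chromen-4-one
Product: 9 6-iodo-7-(methoxymethoxy)-3-[4-(methoxymethoxy)phenyl]-4-oxo-4H-chromen-5-yl acetate
Conditions: Ac2O, pyridine, DMAP (cat.), CH2Cl2, rt
Reagents that add atoms: acetic anhydride, CC(=O)OC(C)=O
Why: DMAP-catalysed O-acylation of the hindered phenol; masking the 5-OH keeps the next step from running on to a furan that lacks the C3 acyl group.

Step 7
Reactants: 9 6-iodo-7-(methoxymethoxy)-3-[4-(methoxymethoxy)phenyl]-4-oxo-4H-chromen-5-yl acetate; 3 1-ethynyl-4-(methoxymethoxy)benzene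
Product: 10 7-(methoxymethoxy)-3-[4-(methoxymethoxy)phenyl]-6-{[4-(methoxymethoxy)phenyl]ethynyl}-4-oxo-4H-chromen-5-yl acetate
Conditions: PdCl2(PPh3)2 (5 mol %), CuI (5 mol %), Et3N, DMF, 50 °C, degassed
Reagents that add atoms: none
Why: Sonogashira coupling of an aryl iodide with a terminal alkyne; with the phenol acetylated no oxygen nucleophile is available for metal-mediated cycloisomerization. A tertiary amine is used because secondary amines would attack C2 of the pyranone and the activated aryl acetate.

Step 8
Reactants: 10 7-(methoxymethoxy)-3-[4-(methoxymethoxy)phenyl]-6-{[4-(methoxymethoxy)phenyl]ethynyl}-4-oxo-4H-chromen-5-yl acetate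
Product: 11 5-hydroxy-7-(methoxymethoxy)-3-[4-(methoxymethoxy)phenyl]-6-{[4-(methoxymethoxy)phenyl]ethynyl}-4H-chromen-4-one
Conditions: K2CO3 (0.2 equiv), MeOH–THF (1:1), 0 °C; AcOH quench
Reagents that add atoms: none
Why: Base-catalysed transesterification of an aryl acetate, fast because the leaving phenoxide is stabilized by the peri carbonyl. Low temperature and catalytic base should avoid methoxide attack at C2 and base-induced 5-endo-dig closure.

Step 9
Reactants: 11 5-hydroxy-7-(methoxymethoxy)-3-[4-(methoxymethoxy)phenyl]-6-{[4-(methoxymethoxy)phenyl]ethynyl}-4H-chromen-4-one; 5 1-iodo-2,4-bis(methoxymethoxy)benzene; 12 carbon monoxide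
Product: 13 3-[2,4-bis(methoxymethoxy)benzoyl]-4-(methoxymethoxy)-2,8-bis[4-(methoxymethoxy)phenyl]-9H-furo[2,3-f]chromen-9-one
Conditions: Pd(PPh3)4 (10 mol %), KOAc (4 equiv), CO (1 atm), MeCN–THF, 50 °C
Reagents that add atoms: none
Why: Oxidative addition of 5 to zerovalent palladium and migratory insertion of 12 give an aroyl complex of divalent palladium, which binds the alkyne of 11 as a π-acid. The 5-oxygen, deprotonated reversibly by acetate, attacks the distal alkyne carbon anti to palladium in a 5-endo-dig closure that makes O1–C2 and leaves a C3–palladium bond; reductive elimination then joins C3 to the aroyl carbon and returns zerovalent palladium. The closest known reaction type is the palladium-catalysed carbonylative cyclization of 2-alkynylphenols with aryl iodides to 2-substituted 3-aroylbenzofurans, here run on a phenol that is part of a chromone. One ring, the furan, is closed (5-endo-dig); no stereocentre is formed. Acyl transfer has to outrun direct aryl transfer, which the CO atmosphere and the fast insertion expected for an electron-rich ortho-alkoxyaryl palladium species favour. Cycloisomerization to the C3-unsubstituted furan is held back by the weak base, the moderate temperature and the absence of copper. Aroylation at the phenol oxygen is disfavoured because the chelated, doubly flanked 5-OH is a poor intermolecular nucleophile but is held next to the activated alkyne. Regiochemistry cannot vary: only the 5-OH is free and the alkyne sits on C6, so ring C ends on C2 and the aroyl group on C3.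

Step 10
Reactants: 13 3-[2,4-bis(methoxymethoxy)benzoyl]-4-(methoxymethoxy)-2,8-bis[4-(methoxymethoxy)phenyl]-9H-furo[2,3-f]chromen-9-one
Product: 15 (±)-3-[2,4-bis(methoxymethoxy)benzoyl]-4-(methoxymethoxy)-2,8-bis[4-(methoxymethoxy)phenyl]-7,8-dihydro-9H-furo[2,3-f]chromen-9-one, via lithium enolate 14 (not isolated)
Conditions: LiBH(s-Bu)3 (1.2 equiv), THF, −78 °C; AcOH, −78 °C
Reagents that add atoms: none
Why: Conjugate hydride addition of a bulky trialkylborohydride to the unsubstituted C7 of the chromone, a known way from isoflavones to isoflavanones; the C3 aroyl carbonyl is a vinylogous ester flanked by ring C and two ortho oxygens and should not compete at −78 °C. Protonation of enolate 14 in the cold creates C8 as a racemic centre, which is of no consequence because step 12 removes it.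

Step 11
Reactants: 15 (±)-3-[2,4-bis(methoxymethoxy)benzoyl]-4-(methoxymethoxy)-2,8-bis[4-(methoxymethoxy)phenyl]-7,8-dihydro-9H-furo[2,3-f]chromen-9-one
Product: 16 (±)-3-(2,4-dihydroxybenzoyl)-4-hydroxy-2,8-bis(4-hydroxyphenyl)-7,8-dihydro-9H-furo[2,3-f]chromen-9-one
Conditions: HCl (1.25 M in MeOH), THF, 40 °C
Reagents that add atoms: none
Why: Acid-catalysed acetal exchange of five aryl MOM ethers with methanol; it is done at the isoflavanone stage because the ketones, the furan and the saturated pyranone are indifferent to acid, whereas the final enone would not be.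

Step 12
Reactants: 16 (±)-3-(2,4-dihydroxybenzoyl)-4-hydroxy-2,8-bis(4-hydroxyphenyl)-7,8-dihydro-9H-furo[2,3-f]chromen-9-one
Product: 18 1-[3-(2,4-dihydroxybenzoyl)-4,6-dihydroxy-2-(4-hydroxyphenyl)-1-benzofuran-7-yl]-2-(4-hydroxyphenyl)prop-2-en-1-one (the target), via hexapotassium phenoxide 17 (not isolated)
Conditions: KN(SiMe3)2 (6.5 equiv), THF–DMPU, −78 → −10 °C, ca. 5 mM, degassed, Ar; then cannulation into AcOH–THF at −78 °C, cold work-up at pH 4–5
Reagents that add atoms: none
Why: E1cB retro-oxa-Michael opening of a chroman-4-one, the reaction type by which flavanones give 2'-hydroxychalcones and by which isoflavanone enolates are known to open. After the five phenols are deprotonated, the sixth equivalent of the hindered, non-nucleophilic amide removes H8; the enolate expels aryloxide O6, and the equilibrium is drawn to 17 because a weakly basic ortho-acylphenoxide is formed at the expense of the amide. Inverse quench into cold acid should protonate all phenoxides faster than the oxygen can add back, and neutral 18 recloses only under base catalysis.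

## Compound list

1 | 4-hydroxybenzaldehyde | O=Cc1ccc(O)cc1 | starting material
2 | 4-(methoxymethoxy)benzaldehyde | COCOc1ccc(C=O)cc1 | intermediate
3 | 1-ethynyl-4-(methoxymethoxy)benzene | C#Cc1ccc(OCOC)cc1 | intermediate
4 | 4-iodobenzene-1,3-diol (4-iodoresorcinol) | Oc1ccc(I)c(O)c1 | starting material
5 | 1-iodo-2,4-bis(methoxymethoxy)benzene | COCOc1ccc(I)c(OCOC)c1 | intermediate
6 | genistein, 5,7-dihydroxy-3-(4-hydroxyphenyl)-4H-chromen-4-one | O=c1c(-c2ccc(O)cc2)coc2cc(O)cc(O)c12 | starting material
7 | 5-hydroxy-7-(methoxymethoxy)-3-[4-(methoxymethoxy)phenyl]-4H-chromen-4-one | O=c1c(-c2ccc(OCOC)cc2)coc2cc(OCOC)cc(O)c12 | intermediate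
8 | 5-hydroxy-6-iodo-7-(methoxymethoxy)-3-[4-(methoxymethoxy)phenyl]-4H-chromen-4-one | O=c1c(-c2ccc(OCOC)cc2)coc2cc(OCOC)c(I)c(O)c12 | intermediate
9 | 6-iodo-7-(methoxymethoxy)-3-[4-(methoxymethoxy)phenyl]-4-oxo-4H-chromen-5-yl acetate | O=c1c(-c2ccc(OCOC)cc2)coc2cc(OCOC)c(I)c(OC(C)=O)c12 | intermediate
10 | 7-(methoxymethoxy)-3-[4-(methoxymethoxy)phenyl]-6-{[4-(methoxymethoxy)phenyl]ethynyl}-4-oxo-4H-chromen-5-yl acetate | O=c1c(-c2ccc(OCOC)cc2)coc2cc(OCOC)c(C#Cc3ccc(OCOC)cc3)c(OC(C)=O)c12 | intermediate
11 | 5-hydroxy-7-(methoxymethoxy)-3-[4-(methoxymethoxy)phenyl]-6-{[4-(methoxymethoxy)phenyl]ethynyl}-4H-chromen-4-one | O=c1c(-c2ccc(OCOC)cc2)coc2cc(OCOC)c(C#Cc3ccc(OCOC)cc3)c(O)c12 | intermediate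
12 | carbon monoxide | [C-]#[O+] | starting material
13 | 3-[2,4-bis(methoxymethoxy)benzoyl]-4-(methoxymethoxy)-2,8-bis[4-(methoxymethoxy)phenyl]-9H-furo[2,3-f]chromen-9-one (isoflavone with a furan fused through the 5-oxygen and C6) | O=c1c(-c2ccc(OCOC)cc2)coc2cc(OCOC)c3c(C(=O)c4ccc(OCOC)cc4OCOC)c(-c4ccc(OCOC)cc4)oc3c12 | intermediate
14 | lithium enolate of 15 (formed in the flask) | [Li+].[O-]C1=C(c2ccc(OCOC)cc2)COc2cc(OCOC)c3c(C(=O)c4ccc(OCOC)cc4OCOC)c(-c4ccc(OCOC)cc4)oc3c12 | intermediate
15 | (±)-3-[2,4-bis(methoxymethoxy)benzoyl]-4-(methoxymethoxy)-2,8-bis[4-(methoxymethoxy)phenyl]-7,8-dihydro-9H-furo[2,3-f]chromen-9-one (racemic at C8) | O=C1C(c2ccc(OCOC)cc2)COc2cc(OCOC)c3c(C(=O)c4ccc(OCOC)cc4OCOC)c(-c4ccc(OCOC)cc4)oc3c12 | intermediate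
16 | (±)-3-(2,4-dihydroxybenzoyl)-4-hydroxy-2,8-bis(4-hydroxyphenyl)-7,8-dihydro-9H-furo[2,3-f]chromen-9-one (racemic at C8) | O=C1C(c2ccc(O)cc2)COc2cc(O)c3c(C(=O)c4ccc(O)cc4O)c(-c4ccc(O)cc4)oc3c12 | intermediate
17 | hexapotassium hexaphenoxide of 18 (formed in the flask) | C=C(C(=O)c1c([O-])cc([O-])c2c(C(=O)c3ccc([O-])cc3[O-])c(-c3ccc([O-])cc3)oc12)c1ccc([O-])cc1.[K+].[K+].[K+].[K+].[K+].[K+] | intermediate
18 | 1-[3-(2,4-dihydroxybenzoyl)-4,6-dihydroxy-2-(4-hydroxyphenyl)-1-benzofuran-7-yl]-2-(4-hydroxyphenyl)prop-2-en-1-one | C=C(C(=O)c1c(O)cc(O)c2c(C(=O)c3ccc(O)cc3O)c(-c3ccc(O)cc3)oc12)c1ccc(O)cc1 | target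

## Step count and least certain steps

Total step count: 12. Longest linear sequence: 9 steps (6 → 18 through steps 4–12).

For step 9 (key step), the carbonylation may lose to three other processes: closure of the alkynylphenol without acyl transfer, direct aryl transfer before CO uptake, and aroylation at the phenol oxygen. Oxidative addition of the hindered, electron-rich iodide is slowed under CO, which gives these processes time. The fallback separates ring closure from acylation; it sets out from 11 and 5 and returns at 13.
- Iodocyclization of 11 (I2, NaHCO3, MeCN, rt) should give 3-iodo-4-(methoxymethoxy)-2,8-bis[4-(methoxymethoxy)phenyl]-9H-furo[2,3-f]chromen-9-one F1.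
- Iodine–lithium exchange on 5 (n-BuLi, THF, −78 °C), B(Oi-Pr)3 and aqueous work-up should give [2,4-bis(methoxymethoxy)phenyl]boronic acid F2.
- Carbonylative Suzuki–Miyaura coupling of F1 with F2 and 12 (PdCl2(dppf), K2CO3, anisole, 80 °C) would then give 13.

For step 12, the opening may stop short if the polyanion equilibrium is less favourable than estimated. The oxygen may add back during protonation or work-up, phenoxides of one molecule may add to the enone of another, and the enolate or polyphenoxide may autoxidize. The fallback opens the ring while the phenols are still protected; it sets out from 15 and returns at 18.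
- KN(SiMe3)2 (1.1 equiv, THF, −78 → 0 °C) opens the monoanion, and the single aryloxide is trapped with MOMCl. This should give 1-{3-[2,4-bis(methoxymethoxy)benzoyl]-4,6-bis(methoxymethoxy)-2-[4-(methoxymethoxy)phenyl]-1-benzofuran-7-yl}-2-[4-(methoxymethoxy)phenyl]prop-2-en-1-one F3, which cannot reclose.
- The six acetals are then removed without base (methanolic HCl at rt, or Me3SiBr in CH2Cl2 at −30 °C) to give 18. Acid-catalysed addition to a terminal methylene is expected to be slow because the β-carbon is primary.

For step 10, the hydride may add 1,2 to the C3 aroyl ketone or to the chromone carbonyl. Enolate 14 may also open before the quench and take up a second hydride at the freed enone. The fallback, from 13 to 15, replaces the hydride by heterogeneous catalytic transfer hydrogenation (Pd/C, HCO2NH4, MeOH–THF, 55 °C), which saturates the C7=C8 bond without forming an enolate. No compound outside the list is made (F0).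

For step 5, iodination may fall on C8 or on both positions, since both are activated, and poorly buffered HCl may strip an acetal. The fallback replaces halogenation by a reaction that is ortho-specific for mechanistic reasons; it sets out from 7 and returns at 10.
- Magnesium-phenoxide formylation of 7 (MgCl2, Et3N, paraformaldehyde, MeCN, reflux) delivers formaldehyde within a chelate and can reach only C6. It should give 5-hydroxy-7-(methoxymethoxy)-3-[4-(methoxymethoxy)phenyl]-4-oxo-4H-chromene-6-carbaldehyde F4.
- Ohira–Bestmann homologation gives 6-ethynyl-5-hydroxy-7-(methoxymethoxy)-3-[4-(methoxymethoxy)phenyl]-4H-chromen-4-one F5.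
- Acetylation gives 6-ethynyl-7-(methoxymethoxy)-3-[4-(methoxymethoxy)phenyl]-4-oxo-4H-chromen-5-yl acetate F6.
- Sonogashira coupling of F6 with 1-iodo-4-(methoxymethoxy)benzene F7 (one acetal protection from the commercial phenol) gives 10.

## Further compounds

F1 | step 9 | 3-iodo-4-(methoxymethoxy)-2,8-bis[4-(methoxymethoxy)phenyl]-9H-furo[2,3-f]chromen-9-one | O=c1c(-c2ccc(OCOC)cc2)coc2cc(OCOC)c3c(I)c(-c4ccc(OCOC)cc4)oc3c12
F2 | step 9 | [2,4-bis(methoxymethoxy)phenyl]boronic acid | COCOc1ccc(B(O)O)c(OCOC)c1
F3 | step 12 | 1-{3-[2,4-bis(methoxymethoxy)benzoyl]-4,6-bis(methoxymethoxy)-2-[4-(methoxymethoxy)phenyl]-1-benzofuran-7-yl}-2-[4-(methoxymethoxy)phenyl]prop-2-en-1-one | C=C(C(=O)c1c(OCOC)cc(OCOC)c2c(C(=O)c3ccc(OCOC)cc3OCOC)c(-c3ccc(OCOC)cc3)oc12)c1ccc(OCOC)cc1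
F0 | step 10 | none | none
F4 | step 5 | 5-hydroxy-7-(methoxymethoxy)-3-[4-(methoxymethoxy)phenyl]-4-oxo-4H-chromene-6-carbaldehyde | O=Cc1c(OCOC)cc2occ(-c3ccc(OCOC)cc3)c(=O)c2c1O
F5 | step 5 | 6-ethynyl-5-hydroxy-7-(methoxymethoxy)-3-[4-(methoxymethoxy)phenyl]-4H-chromen-4-one | C#Cc1c(OCOC)cc2occ(-c3ccc(OCOC)cc3)c(=O)c2c1O
F6 | step 5 | 6-ethynyl-7-(methoxymethoxy)-3-[4-(methoxymethoxy)phenyl]-4-oxo-4H-chromen-5-yl acetate | C#Cc1c(OCOC)cc2occ(-c3ccc(OCOC)cc3)c(=O)c2c1OC(C)=O
F7 | step 5 | 1-iodo-4-(methoxymethoxy)benzene | COCOc1ccc(I)cc1
A1 | alternative 1 | [6-ethoxy-4-hydroxy-2-(4-methoxyphenyl)-1-benzofuran-3-yl](2,4-dimethoxyphenyl)methanone | CCOc1cc(O)c2c(C(=O)c3ccc(OC)cc3OC)c(-c3ccc(OC)cc3)oc2c1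
A2 | alternative 1 | 2-diazo-1-[4-(2,4-dimethoxybenzoyl)-5-(4-methoxyphenyl)furan-2-yl]ethan-1-one | [N-]=[N+]=CC(=O)c1cc(C(=O)c2ccc(OC)cc2OC)c(-c2ccc(OC)cc2)o1
A3 | alternative 1 | ethoxyacetylene | C#COCC
A4 | alternative 2 | 1-{6-hydroxy-4-(methoxymethoxy)-2-[4-(methoxymethoxy)phenyl]-3-[2,4-bis(methoxymethoxy)benzoyl]-1-benzofuran-7-yl}-2-[4-(methoxymethoxy)phenyl]ethan-1-one | O=C(Cc1ccc(OCOC)cc1)c1c(O)cc(OCOC)c2c(C(=O)c3ccc(OCOC)cc3OCOC)c(-c3ccc(OCOC)cc3)oc12
A5 | alternative 2 | 3-[2,4-bis(methoxymethoxy)benzoyl]-4-(methoxymethoxy)-2-[4-(methoxymethoxy)phenyl]-7-(trimethylsilyl)-1-benzofuran-6-yl trifluoromethanesulfonate | C[Si](C)(C)c1c(OS(=O)(=O)C(F)(F)F)cc(OCOC)c2c(C(=O)c3ccc(OCOC)cc3OCOC)c(-c3ccc(OCOC)cc3)oc12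
A6 | alternative 2 | [4-(methoxymethoxy)phenyl]acetic acid | OC(=O)Cc1ccc(OCOC)cc1
A7 | alternative 3 | [4,6-dimethoxy-2-(4-methoxyphenyl)-1-benzofuran-3-yl](2,4-dimethoxyphenyl)methanone | COc1ccc(cc1)-c1oc2cc(OC)cc(OC)c2c1C(=O)c1ccc(OC)cc1OC
A8 | alternative 3 | (Z)-3-[(3,5-dimethoxyphenoxy)amino]-1-(2,4-dimethoxyphenyl)-3-(4-methoxyphenyl)prop-2-en-1-one | COc1ccc(cc1)/C(NOc1cc(OC)cc(OC)c1)=C/C(=O)c1ccc(OC)cc1OC
A9 | alternative 3 | 1-(2,4-dimethoxyphenyl)-3-(4-methoxyphenyl)propane-1,3-dione | COc1ccc(cc1)C(=O)CC(=O)c1ccc(OC)cc1OC
A10 | alternative 3 | O-(3,5-dimethoxyphenyl)hydroxylamine | NOc1cc(OC)cc(OC)c1
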